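**Retrosynthetic overview**
1. C8–OMe is cut last: the target comes from 5-hydroxy-2',3',7-trimethoxyflavone (4) by a late para-C–H methoxylation (C–O bond formation).
2. The pyranone O1–C2 bond is cut next: 4 comes from a 2',6'-dihydroxychalcone (3) by oxidative oxa-cyclisation (C–O bond formation). The A ring of 3 is symmetric, so only one flavone can form.
3. The enone Cα=Cβ bond is cut: 3 comes from acetophenone 1 and aldehyde 2 by Claisen–Schmidt condensation.
4. Ring order: rings A and B are bought; the pyranone ring C is closed in step 2; no ring is formed afterwards.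

Assumption: the target has no stereocentre and is achiral, so "single enantiomer" needs no stereocontrol; the only stereo-element in the route (the E alkene of 3) disappears on cyclisation.

**Step 1**
Reactants: 1 (2',6'-dihydroxy-4'-methoxyacetophenone) and 2 (2,3-dimethoxybenzaldehyde)
Product: 3 (E)-1-(2,6-dihydroxy-4-methoxyphenyl)-3-(2,3-dimethoxyphenyl)prop-2-en-1-one
Conditions: KOH (10 equiv, 50% aq.), EtOH, 0 °C → rt, 48 h; then cold 2 M HCl to pH 3
Reagents that add atoms: none
Why: Claisen–Schmidt (crossed aldol) condensation, in which the acetyl group is the only enolisable position, the aldehyde cannot self-condense, and E1cB dehydration gives the conjugated E-enone as the thermodynamic isomer.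

**Step 2**
Reactants: 3 (the 2',6'-dihydroxychalcone)
Product: 4 5-hydroxy-7-methoxy-2-(2,3-dimethoxyphenyl)-4H-chromen-4-one (5-hydroxy-2',3',7-trimethoxyflavone)
Conditions: I2 (10 mol %), DMSO, 130 °C, 2 h
Reagents that add atoms: none
Why: Iodine-catalysed oxidative cyclisation of a 2'-hydroxychalcone (6-endo oxa-Michael C–O closure and net dehydrogenation, DMSO re-oxidising HI to I2); the two ortho-hydroxyls are equivalent, so a single flavone forms and the second hydroxyl becomes the chelated 5-OH.

**Step 3**
Reactants: 4 (5-hydroxy-2',3',7-trimethoxyflavone)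
Product: 6 target flavone (5-hydroxy-2',3',7,8-tetramethoxyflavone), via quinone monoketal 5 (not isolated)
Conditions: PhI(OAc)2 (2.3 equiv), MeOH–CH2Cl2 (4:1), 0 °C → rt; then Zn dust (5 equiv), AcOH (10 equiv), 0 °C → rt, one pot
Reagents that add atoms: methanol (CO)
Why: Proposed new method: net para-C–H methoxylation of a peri-chelated 5-hydroxyflavone by deliberate over-oxidation and reductive re-aromatisation — the 5-OH exchanges onto iodine(III) and MeOH attacks the aryloxy-λ3-iodane at C8 (para to the phenolic oxygen, giving a cross-conjugated dienone stabilised by the 7-OMe and O1 donors), the first-formed 8-methoxyphenol (identical with 6) is more easily oxidised than 4 and is driven by the second equivalent to the 8,8-dimethyl monoketal 5, and Zn/AcOH then reduces the dienone with loss of one methoxide to leave exactly one new C8–OMe and a free 5-OH; the closest known reaction types are the iodine(III) oxidation of para-unsubstituted phenols to p-quinone monoketals in methanol, the reductive aromatisation of quinone monoketals to p-alkoxyphenols, and the para-selective Elbs oxidation of 5-hydroxyflavones at C8, which to my knowledge have not been combined into a direct C8–H to C8–OMe conversion on a flavone.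

**Compound list**
1 | 2',6'-dihydroxy-4'-methoxyacetophenone | CC(=O)c1c(O)cc(OC)cc1O | starting material
2 | 2,3-dimethoxybenzaldehyde | COc1cccc(C=O)c1OC | starting material
3 | (E)-1-(2,6-dihydroxy-4-methoxyphenyl)-3-(2,3-dimethoxyphenyl)prop-2-en-1-one | COc1cc(O)c(C(=O)/C=C/c2cccc(OC)c2OC)c(O)c1 | intermediate
4 | 5-hydroxy-7-methoxy-2-(2,3-dimethoxyphenyl)-4H-chromen-4-one | COc1cc(O)c2c(c1)oc(-c1cccc(OC)c1OC)cc2=O | intermediate
5 | 2-(2,3-dimethoxyphenyl)-7,8,8-trimethoxy-4H-chromene-4,5(8H)-dione (flavone-5,8-quinone 8,8-dimethyl monoketal) | COC1=CC(=O)C2=C(OC(=CC2=O)c2cccc(OC)c2OC)C1(OC)OC | intermediate (not isolated)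
6 | 5-hydroxy-2',3',7,8-tetramethoxyflavone | COc1cc(O)c2c(c1OC)oc(-c1cccc(OC)c1OC)cc2=O | target

**Totals**
Total step count: 3. Longest linear sequence: 3 steps (from 1 or 2 to 6).

**Steps most likely to fail**

Step 3 (the proposed new step, highest risk). The first oxidation of the acyl-deactivated, hydrogen-bonded phenol may be slow. Methanol may also attack ortho at C6, which after reduction gives the 5-hydroxy-6,7-dimethoxy isomer. The dimethoxyphenyl ring may be oxidised if forcing conditions are needed. The fallback uses known chemistry, sets out from 4 and comes back at 6. Elbs persulfate oxidation of 4 (K2S2O8, aq. KOH/pyridine, 0–20 °C) attacks para to the phenoxide and gives potassium 2-(2,3-dimethoxyphenyl)-5-hydroxy-7-methoxy-4-oxo-4H-chromen-8-yl sulfate F3. Acid hydrolysis (2 M HCl, Na2SO3, 90 °C) gives 5,8-dihydroxy-7-methoxy-2-(2,3-dimethoxyphenyl)-4H-chromen-4-one F4. MeI (1.05 equiv) with K2CO3 in acetone at rt then methylates only the 8-OH, because the 5-OH is held in the hydrogen bond to C4=O, and gives 6.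

Step 1. The unprotected, doubly chelated acetophenone may condense slowly, and acidification can give chalcone/flavanone mixtures. The fallback sets out from 1 and comes back at 4, bypassing 3 and step 2. LiHMDS (4 equiv) in THF at −78 °C forms the polylithiated ketone, which is C-acylated with commercial 2,3-dimethoxybenzoyl chloride (1 equiv) to give 1-(2,6-dihydroxy-4-methoxyphenyl)-3-(2,3-dimethoxyphenyl)propane-1,3-dione F1. AcOH containing 0.5% H2SO4 at 95 °C cyclodehydrates this diketone to 4; the symmetric A ring again allows only one product.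

Step 2. The electron-rich A ring may be iodinated at C6/C8, or conversion may stop at the flavanone. The fallback sets out from 3 and comes back at 4. NaOAc in refluxing EtOH isomerises the chalcone by oxa-Michael addition to racemic 5-hydroxy-7-methoxy-2-(2,3-dimethoxyphenyl)chroman-4-one F2, whose stereocentre is of no consequence. DDQ (1.5 equiv) in refluxing dioxane then dehydrogenates it to 4 without any iodine electrophile.

**Further compounds**
F1 | step 1 | 1-(2,6-dihydroxy-4-methoxyphenyl)-3-(2,3-dimethoxyphenyl)propane-1,3-dione | COc1cc(O)c(C(=O)CC(=O)c2cccc(OC)c2OC)c(O)c1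
F2 | step 2 | racemic 5-hydroxy-7-methoxy-2-(2,3-dimethoxyphenyl)chroman-4-one | COc1cc(O)c2c(c1)OC(c1cccc(OC)c1OC)CC2=O
F3 | step 3 | potassium 2-(2,3-dimethoxyphenyl)-5-hydroxy-7-methoxy-4-oxo-4H-chromen-8-yl sulfate | COc1cc(O)c2c(c1OS(=O)(=O)[O-])oc(-c1cccc(OC)c1OC)cc2=O.[K+]
F4 | step 3 | 5,8-dihydroxy-7-methoxy-2-(2,3-dimethoxyphenyl)-4H-chromen-4-one | COc1cc(O)c2c(c1O)oc(-c1cccc(OC)c1OC)cc2=O
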